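The constants used here belong to no real substance.

The leftover is what I reckon for this flask: the starting material still unmet at the reading, and the share the dormant form has taken.

    reagent in the reaction phase ⇌ reagent in the second phase, rate k1*([reagent in the reaction phase] - [reagent in the second phase]/K1) per volume of the first phase (K1 = 2.6, k1 = 1.3 s⁻¹)
    starting material + reagent in the reaction phase → target (k2 = 5200 L mol⁻¹ s⁻¹)
    starting material ⇌ dormant form (K3 = 5.1, k3 = 0.044 s⁻¹)

starting material 5.0 mM; reagent in the second phase 5.00 mM; time 4.0 s; volume of the second phase over the first 0.25

- in the second phase: reagent in the second phase; everything else is in the first
- charges count per volume of the first phase; a concentration in a rate is the amount of a species over the volume of its own phase; every rate counts per litre of the first phase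
- what has gone from starting material into another species counts as reacted, even if it can come back
- run time (flask): 4.0 s

1. the target standing at 4.0 s, as a percentage of the starting material charged
2. part of the starting material charged that has reacted at 4.0 s

Reagent reaches the reaction phase through what I call the drain: the transfer coefficient over the partition ratio and the volume ratio, 2.00 s⁻¹, the first-order constant at which the second phase empties into an empty reaction phase. Step 2 at the charged [starting material] runs at 26.0 s⁻¹, faster than the drain, so the equal charges of starting material and reagent should fall together at the drain. Over 4.0 s that is 3.48 powers of ten, leaving a floor of 0.0335% of the reagent in the second phase; this bounds the reagent crossed, and with it the target, but not the conversion, since starting material also leaves as dormant form. The dormant form, formed more slowly than the drain, takes about 2.20%, which puts the target below about 97.8%.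

From below, back-transfer matches step 2 once [starting material] reaches 0.250 mM, a share 5.00% of its charge. Integrating the balance, the log of one over the leftover plus that share over the leftover comes to 8.00. Dropping the log gives a leftover of 0.625%; restoring it gives 1.71% as my upper figure, only 1.77 powers of ten down. The longer tail swells the dormant share, so I take the target above 95.6% and conversion above 98.3%.

The forecast, 96.3% and 98.9%, lies between my two figures for the target and above my lower figure for conversion, and holds that “the reaction consumes the reagent quickly until the tail”.

The flask gives 95.9% and 98.8%, which meet the same limits.

In the neighbour charged with 12 mM of starting material, the drain is unchanged, but reagent is now the limiting reagent, so the target's ceiling falls to 41.7% of the starting material charged. The same 3.48 powers of ten put the floor in the second phase at 0.0335% of its charge. That neighbour reads 41.6% target and 0.0452% of the reagent still in the second phase.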